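Take the ratio first.

| flask | X | Q | G | E | time |
|---|---|---|---|---|---|
| alpha | 0.10 M | 0.0800 M | 0.50 mM | 0.10 M | 4.0 h |
| eta | 0.10 M | 0.0800 M | 1.0 mM | 0.10 M | 4.0 h |
| delta | 0.10 M | 0.0800 M | 2.0 mM | 0.10 M | 4.0 h |

    Q + Z + X → Z + L (k1 = 1.1 × 10⁵ /M²/h)
    G → Z (k2 = 0.54 /h)
    Q + Z + E → Z + D (k3 = 7700 /M²/h)

- amount of L at the end, in percent of the X and E together charged for alpha, eta, delta, in this order
- the course of these numbers from the first flask to the last (falls all the way / falls, then rises / rises all the way / rises, then falls / hardly changes)

- Z is single-handed; X and E are mirror images of each other, charged as a racemate, each of them at the stated concentration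
- "hardly changes" means that all values lie within two and a half points (for a concentration: within two and a half percent of the largest)
- run time (alpha): 4.0 h

Let x and e be the fractions of their own charges of X and E still present.

What do X and E compete for? They compete for the same Q on the same Z: each step runs at its constant times Q, Z and its own substrate, so Q and Z cancel from the ratio of the two losses, and x equals e raised to the power of the selectivity factor, the constant of the X step over that of the E step, 14.3.

How far can the flask go? Q is the limiting reagent, charged at 0.800 of the charge of X, against 2 for X and E together, so if the whole of Q is used, the fractions lost by X and E add up to that figure.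

Solve it. I start by leaving E whole, which puts x at 20.0%; that x, through the power rule, puts e at 89.3%, and repeating this exchange between the balance and the rule brings x to 28.4% and e to 91.6%, so L, which is half of what X lost, comes to 35.8% of X and E together.

And the weak spot? That is the clock, since G in alpha has a half-life of 1.3 h and alpha holds the least of it. Q loses its fraction at a pace of Z times the constants weighted by X and E, a pace that is lowest at the end values just found, and with that lowest pace and Z summed over 4.0 h alpha gets 4.52 e-foldings of Q, which leaves below 1.09% of its charge and costs L below 0.43 percentage points; eta and delta sum twice and 4.00 times that Z, so I commit to a row that hardly changes.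

The forecast says 35.7%, 35.8% and 35.8%, hardly changes, with L set by “the Q stoichiometry rather than by catalyst loading”. The flasks give 35.7%, 35.8% and 35.8%, hardly changes, and alpha holds 0.367% of its Q after 4.00 h.

The shrinking supply of Q is the largest single effect on L in delta : the simulated delta run in which Q does not shrink reads 50.0% against 35.8%, a gap of 14 points. Raised to the power of the selectivity factor 14.3, the 92% of its charge of E left in delta gives 28.4%, and the X left in delta reads 28% of its charge.

Its constants were set for the occasion.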